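## Retrosynthetic overview
1. Labels: ring A is the para-phenylene, ring B the 2-aryloxy-3-hydroxyphenyl ring, ring C the meta-phenylene, and ring D the catechol ring (C1 side chain, C3/C4 oxygens, C5 ether oxygen). C7' is the carbinol carbon and C8' its CH2 neighbour.
2. The (S)-C7'–OH comes from a last-step asymmetric transfer hydrogenation of the macrocyclic C7' ketone, so the labile para-hydroxybenzylic alcohol meets no later reagent.
3. The 18-membered macrocycle is the only ring formed. It comes from a biomimetic oxidative phenol C–O coupling of an acyclic bis(bibenzyl)-type ether. The ring D phenol is oxidised to a half-masked ortho-quinone, the ring A phenol oxygen is captured at C5, and the ring rearomatises.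
4. The seco compound comes from Pd enolate arylation (C8'–ring C), Wittig/hydrogenation (A–B bridge) and SNAr (B–O–C ether).
5. Order: B–O–C ether, A–B bridge, C–D bridge, macrocycle (A–O–D ether), deprotection, stereocentre.

Assumption: the stereodescriptor in the SMILES is read as (S) at C7' (OH > ring D aryl > CH2Ar > H), and salt 4 and ketone 7 are taken as catalogue items.

## Route

Step 1
Reactants: 1 2-fluoro-3-methoxybenzaldehyde; 2 3-bromophenol
Product: 3 2-(3-bromophenoxy)-3-methoxybenzaldehyde
Conditions: K2CO3 (1.5 equiv), DMF, 120 °C, 12 h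
Reagents that add atoms: none
Why: SNAr, in which the ortho-formyl group stabilises the Meisenheimer adduct and fluoride is the best leaving group, so the phenoxide of 2 displaces F without touching the aryl bromide; no stereocentre.

Step 2
Reactants: 3 2-(3-bromophenoxy)-3-methoxybenzaldehyde; 4 [4-(benzyloxy)benzyl]triphenylphosphonium chloride
Product: 6 1-{2-[4-(benzyloxy)phenyl]ethenyl}-2-(3-bromophenoxy)-3-methoxybenzene (E/Z mixture), via phosphorus ylide 5 (not isolated)
Conditions: KOtBu (1.15 equiv), THF, 0 °C, 30 min; then 3, 0 °C to rt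
Reagents that add atoms: none
Why: Wittig olefination of a non-enolisable aldehyde by a semistabilised benzylic ylide; the E/Z ratio is irrelevant because the alkene is saturated in step 4.

Step 3
Reactants: 6 bromo stilbene from step 2; 7 1-(3-hydroxy-4-methoxyphenyl)ethanone (isoacetovanillone)
Product: 8 2-[3-(2-{2-[4-(benzyloxy)phenyl]ethenyl}-6-methoxyphenoxy)phenyl]-1-(3-hydroxy-4-methoxyphenyl)ethanone (E/Z mixture)
Conditions: Pd(OAc)2 (2 mol %), XPhos (4 mol %), NaOtBu (3.2 equiv), THF–toluene, 65 °C; aq NH4Cl work-up
Reagents that add atoms: none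
Why: Buchwald–Hartwig-type Pd-catalysed alpha-arylation of an aryl methyl ketone enolate, in which the bulky biaryl phosphine favours monoarylation, the extra base holds the meta-phenol as an unreactive phenoxide, and the more acidic product is protected as its enolate.

Step 4
Reactants: 8 stilbene ketone from step 3
Product: 9 1-(3-hydroxy-4-methoxyphenyl)-2-(3-{2-[2-(4-hydroxyphenyl)ethyl]-6-methoxyphenoxy}phenyl)ethanone (seco ketone)
Conditions: H2 (1 atm), 10% Pd/C, EtOAc–EtOH 1:1, rt
Reagents that add atoms: none
Why: Heterogeneous catalytic hydrogenation saturates the stilbene and hydrogenolyses the benzyl ether much faster than it attacks the electron-rich para-methoxyaryl ketone under neutral conditions at 1 atm.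

Step 5
Reactants: 9 seco ketone
Product: 10 5-[2-(3-{2-[2-(4-hydroxyphenyl)ethyl]-6-methoxyphenoxy}benzyl)-1,3-dioxolan-2-yl]-2-methoxyphenol (seco ketal)
Conditions: ethylene glycol (10 equiv), p-TsOH·H2O (5 mol %), toluene, Dean–Stark reflux
Reagents that add atoms: ethylene glycol, OCCO
Why: Acid-catalysed ketalisation with azeotropic water removal makes C7' sp3, which removes the acyl conjugation that would make ring D harder to oxidise and would steer nucleophiles to C2 (ortho to the acyl group) in step 6.

Step 6
Reactants: 10 seco ketal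
Product: 12 macrocyclic diaryl ether ketal (18-membered ring; ring D 3-OH 4-OMe 5-O-ring A; ring B OMe; C7' as 1,3-dioxolane), via orthoquinol acetate 11 (not isolated)
Conditions: PhI(OAc)2 (1.05 equiv), CH2Cl2, −78 to −30 °C, 1 h; then syringe pump (10 h) into Cs2CO3 (5 equiv), 4 Å sieves, MeCN, 25 °C, final 1 mM
Reagents that add atoms: none
Why: Proposed new method: PhI(OAc)2 oxidises the electron-rich 2-methoxyphenol of ring D in preference to the 4-alkylphenol of ring A by oxidative acetoxylation at the methoxy-bearing C4, giving orthoquinol acetate 11, in which only the C3 carbonyl of the biosynthetic ortho-quinone is live; in its linear dienone O=C3–C2=C1–C6=C5 the beta carbon C1 is blocked by the side chain, so the caesium phenoxide of ring A can add productively only at C5 (reversible oxa-1,6-addition), loss of AcOH across C4–C5 then rearomatises irreversibly to the A–O–D ether, and 12 cannot be over-oxidised because the oxidant is spent before ring closure; the closest known reaction type is hypervalent-iodine dearomatisation of 2-alkoxyphenols to orthoquinol acetates or masked ortho-benzoquinones followed by conjugate addition of tethered O- or N-nucleophiles or indoles and rearomatisation (oxidative nucleophilic aromatic substitution), here extended to a phenol nucleophile and a large ring; the racemic sp3 C4 of 11 is lost again, so no stereocentre results.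

Step 7
Reactants: 12 macrocyclic diaryl ether ketal
Product: 13 macrocyclic C7' ketone triphenol (ring D 3,4-dihydroxy-5-aryloxy; ring B OH)
Conditions: BBr3 (8 equiv), CH2Cl2, −78 to 0 °C; H2O quench
Reagents that add atoms: none
Why: Lewis-acid ether cleavage, in which BBr3 demethylates both aryl methyl ethers and opens the dioxolane (bromide attacks the O–CH2 of the aryl-stabilised oxocarbenium ion, so the ketone keeps a ketal oxygen), while the diaryl ethers and the ketone are inert; it is run before the carbinol exists because a para-hydroxybenzylic alcohol would ionise.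

Step 8
Reactants: 13 macrocyclic C7' ketone triphenol
Product: 14 target, (S)-C7' carbinol
Conditions: RuCl(p-cymene)[(S,S)-TsDPEN] (2 mol %), HCO2H–Et3N 1:1 (5 equiv), DMF, 30 °C, argon
Reagents that add atoms: none
Why: Noyori–Ikariya asymmetric transfer hydrogenation, in which the conjugated ring D aryl group sits under the eta-6 arene of the catalyst (CH/pi attraction) in the outer-sphere six-membered transition state, so the (S,S)-catalyst delivers hydride to the Re face and gives the (S)-alcohol (same sense as acetophenone to (S)-1-phenylethanol); the near-neutral formate medium keeps the acid-labile product from racemising.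

## Compound list
1 | 2-fluoro-3-methoxybenzaldehyde | COc1cccc(C=O)c1F | starting material
2 | 3-bromophenol | Oc1cccc(Br)c1 | starting material
3 | 2-(3-bromophenoxy)-3-methoxybenzaldehyde | COc1cccc(C=O)c1Oc1cccc(Br)c1 | intermediate
4 | [4-(benzyloxy)benzyl]triphenylphosphonium chloride | [Cl-].c1ccc(cc1)COc1ccc(cc1)C[P+](c1ccccc1)(c1ccccc1)c1ccccc1 | starting material
5 | [4-(benzyloxy)benzylidene]triphenylphosphorane (ylide, not isolated) | c1ccc(cc1)COc1ccc(cc1)C=P(c1ccccc1)(c1ccccc1)c1ccccc1 | intermediate
6 | 1-{2-[4-(benzyloxy)phenyl]ethenyl}-2-(3-bromophenoxy)-3-methoxybenzene (E/Z mixture, geometry left open) | COc1cccc(C=Cc2ccc(OCc3ccccc3)cc2)c1Oc1cccc(Br)c1 | intermediate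
7 | 1-(3-hydroxy-4-methoxyphenyl)ethanone | CC(=O)c1ccc(OC)c(O)c1 | starting material
8 | stilbene ketone (E/Z mixture, geometry left open) | COc1ccc(cc1O)C(=O)Cc1cccc(Oc2c(OC)cccc2C=Cc2ccc(OCc3ccccc3)cc2)c1 | intermediate
9 | seco ketone | COc1ccc(cc1O)C(=O)Cc1cccc(Oc2c(OC)cccc2CCc2ccc(O)cc2)c1 | intermediate
10 | seco ketal (1,3-dioxolane of 9) | COc1ccc(cc1O)C1(Cc2cccc(Oc3c(OC)cccc3CCc3ccc(O)cc3)c2)OCCO1 | intermediate
11 | orthoquinol acetate: 4-substituted 1-methoxy-6-oxocyclohexa-2,4-dien-1-yl acetate (racemic, not isolated) | COC1(OC(C)=O)C=CC(=CC1=O)C2(Cc3cccc(Oc4c(OC)cccc4CCc4ccc(O)cc4)c3)OCCO2 | intermediate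
12 | macrocyclic diaryl ether ketal | Oc1cc2cc(c1OC)Oc1ccc(cc1)CCc1cccc(OC)c1Oc1cccc(c1)CC23OCCO3 | intermediate
13 | macrocyclic C7' ketone triphenol | Oc1cc2cc(c1O)Oc1ccc(cc1)CCc1cccc(O)c1Oc1cccc(c1)CC2=O | intermediate
14 | target, (S)-C7' carbinol | Oc1cc2cc(c1O)Oc1ccc(cc1)CCc1cccc(O)c1Oc1cccc(c1)C[C@@H]2O | target

## Totals
Total step count: 8. Longest linear sequence: 8 (from 1 or 2 to 14).

## Three steps most likely to fail

**Step 6 (oxidative macrocyclisation).** The risks are:
- competing oxidation of the ring A phenol;
- acetyl transfer from 11 to the phenoxide;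
- attack through the ortho carbon of ring A, or SN2'-type attack at C6;
- Diels–Alder dimerisation of 11, or oligomer formation.

The fallback sets out from 6 and comes back at 13. It replaces conjugate addition by a halogen-steered phenoxenium coupling on the regioisomeric (vanilloid) ring D. Bromide 6 is coupled under the step 3 conditions with commercial 4'-hydroxy-3'-methoxyacetophenone to give vanilloid stilbene ketone F1. This is hydrogenated (H2, Pd/C) to vanilloid seco ketone F2 and ketalised as in step 5 to vanilloid seco ketal F3. NBS (3 equiv) with catalytic iPr2NH in CH2Cl2 brominates ortho to both free phenols and gives seco tribromide F4. Tl(NO3)3·3H2O (THF–MeOH, pyridine, 1 mM, −20 °C) oxidises the more electron-rich bromoguaiacol ring. The dibromophenol oxygen, whose ortho carbons are blocked, attacks the bromine-bearing C5 to give macrocyclic bromodienone F5. This is reduced without isolation by Zn/AcOH to dibromo macrocycle F6. H2, Pd/C and Et3N remove the two aryl bromides to give vanilloid macrocyclic ketal F7. BBr3 as in step 7 then converges on 13, because both methylation patterns lead to the same catechol.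

**Step 8 (transfer hydrogenation of the free triphenol ketone).** The risks are:
- sluggish reduction of the electron-rich para-hydroxyaryl ketone;
- catechol binding to ruthenium;
- lower facial selectivity inside the macrocycle;
- erosion of ee through the quinone methide.

The fallback sets out from 13 and comes back at 14. It uses a stoichiometric chiral borane on a protected ketone. TBSCl/imidazole in DMF gives tris(silyl ether) ketone F8. (−)-B-chlorodiisopinocampheylborane (THF, −25 °C, diethanolamine work-up) reduces the aryl/primary-alkyl ketone to (S)-carbinol tris(silyl ether) F9. TBAF buffered with AcOH (THF, 0 °C) releases 14 without forming a free phenoxide next to the carbinol.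

**Step 5 (ketalisation of a hindered, electron-rich deoxybenzoin).** The risks are incomplete conversion and enol ether formation. The fallback sets out from 9 and comes back at 13. It masks C7' by a redox detour instead of a protecting group. NaBH4 in MeOH gives racemic seco carbinol F10. The step 6 protocol takes this through carbinol orthoquinol acetate F11 to macrocyclic racemic carbinol F12. Phenol-tolerant transfer dehydrogenation (RuCl2(PPh3)3, K2CO3, acetone, reflux) gives macrocyclic ketone dimethyl ether F13, and BBr3 as in step 7 gives 13.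

## Further compounds
F1 | step 6 | vanilloid stilbene ketone (E/Z mixture) | COc1cc(ccc1O)C(=O)Cc1cccc(Oc2c(OC)cccc2C=Cc2ccc(OCc3ccccc3)cc2)c1
F2 | step 6 | vanilloid seco ketone | COc1cc(ccc1O)C(=O)Cc1cccc(Oc2c(OC)cccc2CCc2ccc(O)cc2)c1
F3 | step 6 | vanilloid seco ketal | COc1cc(ccc1O)C1(Cc2cccc(Oc3c(OC)cccc3CCc3ccc(O)cc3)c2)OCCO1
F4 | step 6 | seco tribromide | COc1cc(cc(Br)c1O)C1(Cc2cccc(Oc3c(OC)cccc3CCc3cc(Br)c(O)c(Br)c3)c2)OCCO1
F5 | step 6 | macrocyclic bromodienone (racemic, not isolated) | COC1=CC2=CC(Br)(C1=O)Oc1c(Br)cc(cc1Br)CCc1cccc(OC)c1Oc1cccc(c1)CC23OCCO3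
F6 | step 6 | dibromo macrocycle | COc1cc2cc(c1O)Oc1c(Br)cc(cc1Br)CCc1cccc(OC)c1Oc1cccc(c1)CC23OCCO3
F7 | step 6 | vanilloid macrocyclic ketal | COc1cc2cc(c1O)Oc1ccc(cc1)CCc1cccc(OC)c1Oc1cccc(c1)CC23OCCO3
F8 | step 8 | tris(silyl ether) ketone | CC(C)(C)[Si](C)(C)Oc1cc2cc(c1O[Si](C)(C)C(C)(C)C)Oc1ccc(cc1)CCc1cccc(O[Si](C)(C)C(C)(C)C)c1Oc1cccc(c1)CC2=O
F9 | step 8 | (S)-carbinol tris(silyl ether) | CC(C)(C)[Si](C)(C)Oc1cc2cc(c1O[Si](C)(C)C(C)(C)C)Oc1ccc(cc1)CCc1cccc(O[Si](C)(C)C(C)(C)C)c1Oc1cccc(c1)C[C@@H]2O
F10 | step 5 | racemic seco carbinol | COc1ccc(cc1O)C(O)Cc1cccc(Oc2c(OC)cccc2CCc2ccc(O)cc2)c1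
F11 | step 5 | carbinol orthoquinol acetate (stereoisomer mixture, not isolated) | COC1(OC(C)=O)C=CC(=CC1=O)C(O)Cc1cccc(Oc2c(OC)cccc2CCc2ccc(O)cc2)c1
F12 | step 5 | macrocyclic racemic carbinol | Oc1cc2cc(c1OC)Oc1ccc(cc1)CCc1cccc(OC)c1Oc1cccc(c1)CC2O
F13 | step 5 | macrocyclic ketone dimethyl ether | Oc1cc2cc(c1OC)Oc1ccc(cc1)CCc1cccc(OC)c1Oc1cccc(c1)CC2=O
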